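**Strategy**

Ring A (C1–C4, C4a, C8a) is a cyclohexene whose C3=C4 alkene sits one position away from where a Diels–Alder reaction leaves it, next to the carboxyl-bearing quaternary C4a. The route therefore closes ring A by a Lewis-acid Diels–Alder reaction between a citronellal-derived (E)-1-silyl-3-alkyl diene and the enal of an enantioenriched ring B cyclohexa-1,4-diene. One operation forges C4–C4a and C1–C8a, the quaternary centre, the cis ring fusion and a temporary C4–Si stereocentre. Anti-SE2' protodesilylation then shifts the alkene to C3=C4 and relays C4 to C2. Propynal serves as linchpin: each of its two π bonds takes part in one cycloaddition.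

Key step: step 9

Remark on numbering: atoms carry the locants of the hexahydronaphthalene name of the target (ring A = C1, C2, C3, C4, C4a, C8a; ring B = C4a, C5, C6, C7, C8, C8a). The 1,4-disubstituted cyclohexane is trans, as the descriptors of the target require.

Assumption: the (S)-configured oxazaborolidinium catalyst of step 6 is taken to give the (S)-configured cyclohexadiene 10; if the sense of induction proves opposite, the (R)-catalyst is used and nothing else changes.

**Route**

Step 1
Reactants: 1 methyl trans-4-formylcyclohexane-1-carboxylate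
Product: 2 methyl trans-4-ethynylcyclohexane-1-carboxylate
Conditions: dimethyl (1-diazo-2-oxopropyl)phosphonate (1.3 equiv), K2CO3 (2 equiv), MeOH, 0 → 23 °C
Reagents that add atoms: dimethyl (1-diazo-2-oxopropyl)phosphonate, COP(=O)(OC)C(=[N+]=[N-])C(C)=O
Why: Seyferth–Gilbert homologation in its Ohira–Bestmann form should turn the aldehyde into the terminal alkyne under conditions in which the methyl ester only exchanges with the solvent and any epimerisation at the formyl-bearing carbon returns the more stable diequatorial trans isomer.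

Step 2
Reactants: 2 methyl trans-4-ethynylcyclohexane-1-carboxylate
Product: 4 methyl trans-4-[(E)-1-iodoprop-1-en-2-yl]cyclohexane-1-carboxylate, via alkenyl(dimethyl)alane 3 (not isolated)
Conditions: Me3Al (3 equiv), Cp2ZrCl2 (25 mol%), CH2Cl2, 0 → 23 °C; then I2 (1.3 equiv), THF, −30 → 0 °C
Reagents that add atoms: trimethylaluminium, C[Al](C)C; iodine, II
Why: Negishi carboalumination adds methyl and aluminium syn across the terminal alkyne with aluminium at the terminus, and iodinolysis with retention should give the (E)-iodide with iodine cis to the new methyl group, the ester being spared by Me3Al at these temperatures.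

Step 3
Reactants: 5 2-methylbut-1-en-3-yne
Product: 6 4,4,5,5-tetramethyl-2-[(1E)-3-methylbuta-1,3-dien-1-yl]-1,3,2-dioxaborolane
Conditions: pinacolborane (1.05 equiv), Cp2ZrHCl (5 mol%), Et3N (10 mol%), neat, sealed tube, 50 °C
Reagents that add atoms: pinacolborane, CC1(C)OBOC1(C)C
Why: zirconium-catalysed syn hydroboration of the terminal alkyne places boron at the terminus and should give the (E)-dienylboronate while leaving the 1,1-disubstituted alkene alone.

Step 4
Reactants: 4 methyl trans-4-[(E)-1-iodoprop-1-en-2-yl]cyclohexane-1-carboxylate; 6 4,4,5,5-tetramethyl-2-[(1E)-3-methylbuta-1,3-dien-1-yl]-1,3,2-dioxaborolane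
Product: 7 methyl trans-4-[(2E,4E)-6-methylhepta-2,4,6-trien-2-yl]cyclohexane-1-carboxylate
Conditions: Pd(PPh3)4 (5 mol%), K3PO4 (3 equiv), THF/H2O, 45 °C, Ar
Reagents that add atoms: none
Why: Suzuki–Miyaura coupling proceeds with retention of geometry at both alkenyl partners and should deliver the (2E,4E)-triene.

Step 5
Reactants: 8 3,3-diethoxyprop-1-yne
Product: 9 propynal
Conditions: H2SO4 (cat.), H2O, 23 → 60 °C, product distilled out as it forms and kept cold as a CH2Cl2 solution
Reagents that add atoms: water, O
Why: acid-catalysed acetal hydrolysis sets the volatile ynal free, and distillation removes it from the acid before it can polymerise.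

Step 6
Reactants: 7 methyl trans-4-[(2E,4E)-6-methylhepta-2,4,6-trien-2-yl]cyclohexane-1-carboxylate; 9 propynal
Product: 10 methyl trans-4-[(E)-1-[(1S)-2-formyl-5-methylcyclohexa-2,5-dien-1-yl]prop-1-en-2-yl]cyclohexane-1-carboxylate
Conditions: (S)-1-(2-methylphenyl)-3,3-diphenyltetrahydro-1H,3H-pyrrolo[1,2-c][1,3,2]oxazaborole (20 mol%), HN(SO2CF3)2 (18 mol%), 9 (2 equiv), CH2Cl2, −78 °C, Ar
Reagents that add atoms: none
Why: in this catalytic enantioselective Diels–Alder reaction the boron-bound ynal should add only to the terminal diene unit of 7 (the inner one cannot reach s-cis because of its inside methyl group), with the unsubstituted CH2 terminus bonding to the alkyne CH, so that the alkenyl-bearing carbon ends up next to the formyl-bearing carbon, and the shielded catalyst pocket sets this single stereocentre.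

Step 7
Reactants: 11 (S)-citronellal
Product: 12 (3S)-3,7-dimethyl-2-methylideneoct-6-enal
Conditions: aq. HCHO (37%, 1.2 equiv), pyrrolidine (10 mol%), EtCO2H (10 mol%), i-PrOH, 45 °C
Reagents that add atoms: formaldehyde, C=O
Why: amine-catalysed Mannich condensation and elimination (organocatalytic α-methylenation) installs the exo-methylene group at the only enolisable carbon, and the C3 stereocentre is untouched because its hydrogen is not acidified in the cross-conjugated product.

Step 8
Reactants: 12 (3S)-3,7-dimethyl-2-methylideneoct-6-enal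
Product: 13 [(1E,4S)-4,8-dimethyl-3-methylidenenona-1,7-dien-1-yl]trimethylsilane
Conditions: Me3SiCHBr2 (2 equiv), CrCl2 (8 equiv), THF, 23 °C
Reagents that add atoms: (dibromomethyl)trimethylsilane, C[Si](C)(C)C(Br)Br
Why: Takai–Utimoto olefination with the geminal dichromium reagent adds 1,2 to the enal and should give the (E)-alkenylsilane, that is, the 1-silyl-3-alkyl diene.

Step 9
Reactants: 10 methyl trans-4-[(E)-1-[(1S)-2-formyl-5-methylcyclohexa-2,5-dien-1-yl]prop-1-en-2-yl]cyclohexane-1-carboxylate; 13 [(1E,4S)-4,8-dimethyl-3-methylidenenona-1,7-dien-1-yl]trimethylsilane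
Product: 14 (4S,4aR,5S,8aS)-5-[(E)-2-(trans-4-methoxycarbonylcyclohexyl)prop-1-en-1-yl]-7-methyl-2-[(2S)-6-methylhept-5-en-2-yl]-4-(trimethylsilyl)-1,4,4a,5,8,8a-hexahydronaphthalene-4a-carbaldehyde
Conditions: Me2AlCl (1.2 equiv), 13 (2 equiv), CH2Cl2, −78 → −30 °C, Ar; quench with aq. NaHCO3 at −78 °C
Reagents that add atoms: none
Why: Me2AlCl binds the formyl oxygen of 10 and lowers the LUMO of the C4a=C8a enal, which then undergoes a concerted but asynchronous [4+2] cycloaddition with the s-cis diene of 13, the bond from the diene CH2 terminus to the β-carbon (C1–C8a) running ahead of C4–C4a. The closest known reaction type is the Lewis-acid-promoted Diels–Alder reaction of (E)-1-silyl dienes with enals, which delivers cyclic allylsilanes. Ring A closes as an intermolecular suprafacial–suprafacial [4+2] cycloaddition in which both ring bonds form in the same step, so no separate ring-closure mode has to be met. C4a and C8a should emerge cis because the ring B alkene adds suprafacially, on the face anti to the C5 propenyl substituent next to C4a, which places the formyl group cis to that substituent; C4 is set by the formyl-endo transition state, in which the outside silyl group of the (E)-diene ends up cis to the formyl group. The step needs para regiochemistry, secured by the 3-alkyl group that puts the largest HOMO coefficient on the CH2 terminus, and endo selectivity, supported by carbonyl–diene secondary overlap and by the clash that a ring B-endo approach would have with the substituent at C2. Only the enal alkene is activated, only 13 offers a 1,3-diene that can reach s-cis, and Me2AlCl scavenges protons so that the vinylsilane, the new allylsilane and the skipped diene should survive.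

Step 10
Reactants: 14 the C4-silylated Diels–Alder adduct
Product: 15 (2R,4aR,5S,8aR)-5-[(E)-2-(trans-4-methoxycarbonylcyclohexyl)prop-1-en-1-yl]-7-methyl-2-[(2S)-6-methylhept-5-en-2-yl]-1,2,4a,5,8,8a-hexahydronaphthalene-4a-carbaldehyde
Conditions: CF3CO2H (3 equiv), CH2Cl2, −20 → 0 °C; aq. NaHCO3
Reagents that add atoms: none
Why: protodesilylation of the allylsilane in the anti-SE2' mode should protonate C2 on the face opposite the C4–Si bond through the β-silyl cation, so the alkene moves to C3=C4 and the side chain at C2 ends up cis to the formyl group (2R), the allylsilane being far more nucleophilic than the three other trisubstituted alkenes.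

Step 11
Reactants: 15 the C4a aldehyde
Product: 16 (2R,4aR,5S,8aR)-5-[(E)-2-(trans-4-methoxycarbonylcyclohexyl)prop-1-en-1-yl]-7-methyl-2-[(2S)-6-methylhept-5-en-2-yl]-1,2,4a,5,8,8a-hexahydronaphthalene-4a-carboxylic acid
Conditions: NaClO2 (3 equiv), NaH2PO4 (4 equiv), 2-methylbut-2-ene (20 equiv), t-BuOH/H2O, 0 → 23 °C
Reagents that add atoms: sodium chlorite, [Na+].[O-]Cl=O
Why: Pinnick oxidation should convert the neopentyl aldehyde, which has no α-hydrogen, into the acid while the excess alkene scavenger takes up hypochlorous acid before it reaches the four alkenes.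

Step 12
Reactants: 16 the C4a acid methyl ester
Product: 18 (2R,4aR,5S,8aR)-5-[(E)-2-(trans-4-carboxycyclohexyl)prop-1-en-1-yl]-7-methyl-2-[(2S)-6-methylhept-5-en-2-yl]-1,2,4a,5,8,8a-hexahydronaphthalene-4a-carboxylic acid (target), via dilithium dicarboxylate 17 (not isolated)
Conditions: LiOH (5 equiv), THF/MeOH/H2O, 23 °C; then 1 M HCl to pH 3, 0 °C
Reagents that add atoms: lithium hydroxide, [Li+].[OH-]
Why: saponification of the unhindered secondary methyl ester followed by mild acidification should give the diacid, the stereocentre next to that ester already being the thermodynamically preferred trans one.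

**Compound list**

1 | methyl trans-4-formylcyclohexane-1-carboxylate | O=C[C@H]1CC[C@H](C(=O)OC)CC1 | starting material
2 | methyl trans-4-ethynylcyclohexane-1-carboxylate | C#C[C@H]1CC[C@H](C(=O)OC)CC1 | intermediate
3 | methyl trans-4-[(E)-1-(dimethylalumanyl)prop-1-en-2-yl]cyclohexane-1-carboxylate | C[Al](C)/C=C(\C)[C@H]1CC[C@H](C(=O)OC)CC1 | intermediate
4 | methyl trans-4-[(E)-1-iodoprop-1-en-2-yl]cyclohexane-1-carboxylate | I/C=C(\C)[C@H]1CC[C@H](C(=O)OC)CC1 | intermediate
5 | 2-methylbut-1-en-3-yne | C=C(C)C#C | starting material
6 | 4,4,5,5-tetramethyl-2-[(1E)-3-methylbuta-1,3-dien-1-yl]-1,3,2-dioxaborolane | C=C(C)/C=C/B1OC(C)(C)C(C)(C)O1 | intermediate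
7 | methyl trans-4-[(2E,4E)-6-methylhepta-2,4,6-trien-2-yl]cyclohexane-1-carboxylate | C=C(C)/C=C/C=C(\C)[C@H]1CC[C@H](C(=O)OC)CC1 | intermediate
8 | 3,3-diethoxyprop-1-yne | C#CC(OCC)OCC | starting material
9 | propynal | C#CC=O | intermediate
10 | methyl trans-4-[(E)-1-[(1S)-2-formyl-5-methylcyclohexa-2,5-dien-1-yl]prop-1-en-2-yl]cyclohexane-1-carboxylate | O=CC1=CCC(C)=C[C@H]1/C=C(\C)[C@H]1CC[C@H](C(=O)OC)CC1 | intermediate
11 | (S)-citronellal, (3S)-3,7-dimethyloct-6-enal | CC(C)=CCC[C@H](C)CC=O | starting material
12 | (3S)-3,7-dimethyl-2-methylideneoct-6-enal | CC(C)=CCC[C@H](C)C(=C)C=O | intermediate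
13 | [(1E,4S)-4,8-dimethyl-3-methylidenenona-1,7-dien-1-yl]trimethylsilane | CC(C)=CCC[C@H](C)C(=C)/C=C/[Si](C)(C)C | intermediate
14 | (4S,4aR,5S,8aS)-5-[(E)-2-(trans-4-methoxycarbonylcyclohexyl)prop-1-en-1-yl]-7-methyl-2-[(2S)-6-methylhept-5-en-2-yl]-4-(trimethylsilyl)-1,4,4a,5,8,8a-hexahydronaphthalene-4a-carbaldehyde | CC(C)=CCC[C@H](C)C1=C[C@H]([Si](C)(C)C)[C@]2(C=O)[C@@H](CC(C)=C[C@H]2/C=C(\C)[C@H]2CC[C@H](C(=O)OC)CC2)C1 | intermediate
15 | (2R,4aR,5S,8aR)-5-[(E)-2-(trans-4-methoxycarbonylcyclohexyl)prop-1-en-1-yl]-7-methyl-2-[(2S)-6-methylhept-5-en-2-yl]-1,2,4a,5,8,8a-hexahydronaphthalene-4a-carbaldehyde | CC(C)=CCC[C@H](C)[C@@H]1C=C[C@]2(C=O)[C@@H](CC(C)=C[C@H]2/C=C(\C)[C@H]2CC[C@H](C(=O)OC)CC2)C1 | intermediate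
16 | (2R,4aR,5S,8aR)-5-[(E)-2-(trans-4-methoxycarbonylcyclohexyl)prop-1-en-1-yl]-7-methyl-2-[(2S)-6-methylhept-5-en-2-yl]-1,2,4a,5,8,8a-hexahydronaphthalene-4a-carboxylic acid | CC(C)=CCC[C@H](C)[C@@H]1C=C[C@]2(C(=O)O)[C@@H](CC(C)=C[C@H]2/C=C(\C)[C@H]2CC[C@H](C(=O)OC)CC2)C1 | intermediate
17 | dilithium salt of the target diacid | CC(C)=CCC[C@H](C)[C@@H]1C=C[C@]2(C(=O)[O-])[C@@H](CC(C)=C[C@H]2/C=C(\C)[C@H]2CC[C@H](C(=O)[O-])CC2)C1.[Li+].[Li+] | intermediate
18 | (2R,4aR,5S,8aR)-5-[(E)-2-(trans-4-carboxycyclohexyl)prop-1-en-1-yl]-7-methyl-2-[(2S)-6-methylhept-5-en-2-yl]-1,2,4a,5,8,8a-hexahydronaphthalene-4a-carboxylic acid | CC(C)=CCC[C@H](C)[C@@H]1C=C[C@]2(C(=O)O)[C@@H](CC(C)=C[C@H]2/C=C(\C)[C@H]2CC[C@H](C(=O)O)CC2)C1 | target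

**Step count and risks**

Total step count: 12. Longest linear sequence: 8 steps (steps 1, 2, 4, 6, 9, 10, 11 and 12, from compound 1).

The three steps most likely to fail:

Step 9. The trisubstituted enal, flanked by the C5 substituent, may add too slowly to the only weakly activated silyl diene, and a competing exo approach would erode the configuration at C4 and hence at C2. The fallback reverses the order of the two cycloadditions. It sets out from 13 and 9: the oxazaborolidinium-catalysed Diels–Alder reaction of step 6 is run on the unhindered alkyne with diene 13, using whichever catalyst enantiomer leads to the 6S adduct, and should give (6S)-4-[(2S)-6-methylhept-5-en-2-yl]-6-(trimethylsilyl)cyclohexa-1,4-diene-1-carbaldehyde F1, in which C4–C4a and C1–C8a are again made in one cycloaddition. The Me2AlCl-promoted Diels–Alder reaction of F1 with the more electron-rich triene 7, anti to the silyl group and formyl-endo, then closes ring B and comes back to the route at 14.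

Step 6. Enantiofacial discrimination on a linear ynal may be insufficient, and the acid catalyst may trigger oligomerisation of the triene or aromatisation of the skipped diene. The fallback sets the stereocentre by iminium catalysis. It sets out from 7: Diels–Alder reaction with acrolein under (5R)-5-benzyl-2,2,3-trimethylimidazolidin-4-one hydrochloride (the catalyst enantiomer being chosen for this product) should give the endo adduct methyl trans-4-[(E)-1-[(1S,6S)-6-formyl-3-methylcyclohex-2-en-1-yl]prop-1-en-2-yl]cyclohexane-1-carboxylate F2. α-Bromination through its pyrrolidine enamine with N-bromosuccinimide, anti to the propenyl group, gives methyl trans-4-[(E)-1-[(1S,6R)-6-bromo-6-formyl-3-methylcyclohex-2-en-1-yl]prop-1-en-2-yl]cyclohexane-1-carboxylate F3. Anti-E2 elimination with 1,8-diazabicyclo[5.4.0]undec-7-ene at low temperature can only take a hydrogen from the ring CH2, because the bromine is cis to the hydrogen on the propenyl-bearing carbon, and comes back to the route at 10.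

Step 10. The acid may protonate one of the three other trisubstituted alkenes, with cation–olefin cyclisation or alkene migration, and anti delivery of the proton may be incomplete in the congested cis-decalin. The fallback moves the transposition ahead of the closure of ring B. It sets out from 13 and 9 and passes through the silyl dienal F1 described above, which has a doubly allylic C–Si bond and only one other alkene. Protodesilylation of F1 with CF3CO2H should transfer the configuration from the silyl-bearing carbon to the side-chain-bearing carbon and give (4R)-4-[(2S)-6-methylhept-5-en-2-yl]cyclohexa-1,5-diene-1-carbaldehyde F4. The Me2AlCl-promoted Diels–Alder reaction of F4 with triene 7 at the formyl-bearing alkene, anti to the side chain and formyl-endo, comes back to the route at 15.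

Further compounds
F1 | step 9 | (6S)-4-[(2S)-6-methylhept-5-en-2-yl]-6-(trimethylsilyl)cyclohexa-1,4-diene-1-carbaldehyde | CC(C)=CCC[C@H](C)C1=C[C@H]([Si](C)(C)C)C(C=O)=CC1
F2 | step 6 | methyl trans-4-[(E)-1-[(1S,6S)-6-formyl-3-methylcyclohex-2-en-1-yl]prop-1-en-2-yl]cyclohexane-1-carboxylate | O=C[C@H]1CCC(C)=C[C@H]1/C=C(\C)[C@H]1CC[C@H](C(=O)OC)CC1
F3 | step 6 | methyl trans-4-[(E)-1-[(1S,6R)-6-bromo-6-formyl-3-methylcyclohex-2-en-1-yl]prop-1-en-2-yl]cyclohexane-1-carboxylate | O=C[C@@]1(Br)CCC(C)=C[C@H]1/C=C(\C)[C@H]1CC[C@H](C(=O)OC)CC1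
F4 | step 10 | (4R)-4-[(2S)-6-methylhept-5-en-2-yl]cyclohexa-1,5-diene-1-carbaldehyde | CC(C)=CCC[C@H](C)[C@@H]1C=CC(C=O)=CC1
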